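## Structural features

The target is an isoflavone: a 4H-chromen-4-one in which benzo ring A and pyranone ring C are fused along C4a–C8a, with ring B attached through the C3–C1' bond. Ring A carries free hydroxyls at C5 and C7, so C5, C7 and C8a all bear oxygen while C4a bears the C4 carbonyl, which is an acylated phloroglucinol pattern. Ring B is pentasubstituted in one unbroken run: C1' (to C3), C2' (OH), C3' (CH2CH2C(CH3)2OH), C4' (OCH3), C5' (OCH3), leaving only C6'–H. There is no stereocenter, so nothing stereochemical has to be set or preserved. Four sites are fragile:
- the tertiary alcohol, which under acid ionises and is trapped by the neighbouring C2' phenol as a 2,2-dimethylchroman, or dehydrates;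
- C2 of ring C, a vinylogous ester carbon that hydroxide attacks with ring opening and loss of formate;
- the C2=C3 bond, which can be over-reduced;
- ring B itself, a para-alkoxyphenol that oxidises easily.

The real difficulty lies in ring B, where five contiguous substituents must be placed with one phenol kept distinct from two methyl ethers, and in unveiling four hydroxyl groups at the end without acid. The key step uses the ring A pattern: the oxygens on C5, C7 and C8a are all ortho or para to the C4 carbonyl, so ring A can be carried as a 2,4,6-trifluorobenzoyl unit, C3–C4 being made by acylation and ring C closed when the C2 oxygen displaces the fluorine on C8a.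

## Logic of the disconnections

**24 ⇒ 23.** The three O–CH2Ph bonds at C2', C5 and C7 are cut. Hydrogenolysis is neutral, so the tertiary alcohol and the C2' phenol are never together in acid. The gain is that all three phenols fall in a single operation. The demand is that C2=C3 survives the hydrogenation.

**23 ⇒ 21.** The C5–O and C7–O bonds are exchanged for C5–F and C7–F. Fluorine is a small, inert placeholder that is activated for substitution (ortho and para to C4=O) only once ring C exists. The gain is a ring A that needs no protecting group and no regiochemical decision. The demand is two successive aromatic substitutions by a benzyloxide nucleophile without cleavage of ring C at C2.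

**21 ⇒ 17 + 18.** The C3–C4 and O1–C8a bonds are cut. This splits the bicyclic core into an enamine carrying all of ring B and a symmetric acid chloride carrying all of ring A. The demand is C-acylation at the enamine β-carbon, exchange of nitrogen for oxygen at C2, and closure through that oxygen. The tertiary hydroxyl of 17 is left free: it is too hindered to compete with the enamine carbon for 18, which saves a protection and a deprotection and allows an acidic hydrolysis between the two bond-forming events.

**17 ⇒ 12 + 15.** The C2=C3 double bond of the future ring C (the enamine C=C) is cut. A one-carbon homologation of aryl aldehyde 12 that delivers the enamine directly avoids a free, self-condensing arylacetaldehyde and avoids an epoxide-opening and oxidation sequence with a gaseous epoxide. 15 in turn is cut at P–C and N–C into 13, 14 and formaldehyde. The demand is a strongly basic olefination that tolerates the free tertiary hydroxyl at the cost of one extra equivalent of reagent.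

**12 ⇒ 11 ⇒ 9.** First the benzyl O–C bond is cut, then the aryl–CHO bond at C1'. With the phenol free, its hydroxyl directs a formyl group to the only open ortho position, so no halogenation and no second metalation are needed. The demand is that the phenol be unmasked before this point and re-masked as the benzyl ether afterwards.

**9 ⇒ 8 ⇒ 6.** The acetal C–O bond is cut, then the tertiary C–OH bond, going back to the trisubstituted alkene. The gain is that the five-carbon chain comes from a prenyl group. The demand is Markovnikov hydration under non-acidic, mercury-free conditions while the phenol is still masked, so that neither chroman formation nor phenol oxidation can occur.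

**6 ⇒ 2 + 3, and 2 ⇒ 1.** The aryl–CH2 bond at C3' is cut, then the acetal. The C–H between two oxygen substituents of 2 is the most readily lithiated position, and 3 supplies all five chain carbons. The demand is a chelating, base-stable directing group: a benzyl ether would be metalated at its own CH2 and a chloromethyl ether reagent is avoided on safety grounds, so a tetrahydropyranyl acetal is used and exchanged for benzyl only after the metalation chemistry is over.

## Other disconnections considered

**Alternative 1:** The cut is at C4–C4a and O1–C2, giving phloroglucinol A2 and 2-(5,6-dimethoxy-2-oxochroman-8-yl)acrylic acid A3. In the forward sense, A3 in P2O5/CH3SO3H would acylate A2 at carbon (Friedel–Crafts), and the adjacent phenol would then add to the acrylate β-carbon (oxa-Michael) to give the racemic isoflavanone A1.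
- In its favour: ring A is used unprotected, its threefold symmetry removes any regiochemical question, and the dihydrocoumarin lactone holds both the C2' oxygen and the future carbinol carbon in a form that strong acid cannot cyclise or dehydrate.
- Against it here: A1 is one oxidation level too low, so C2–C3 must be dehydrogenated in the presence of free phenols and an oxidisable ring B. The lactone must later accept two methyl nucleophiles next to a chromone carbonyl and three acidic hydroxyls. In the acid medium A3 may polymerise, add to A2 by conjugate hydroarylation, or transfer its lactone acyl group. A3 also needs its own multistep synthesis.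
- Comparison: on protecting-group economy this plan is the better one. On ring A regiochemistry it is the equal of the chosen plan, since both rest on symmetry. On redox economy and on the chemoselectivity of the late steps the chosen plan is stronger, because it reaches the isoflavone oxidation level directly and ends under neutral conditions.

**Alternative 2:** The cut is at C3–C4 with reversed polarity. The substrate is aldehyde–ketone A5, a ring A salicylaldehyde O-alkylated by a ring B α-keto methylene unit. In the forward sense, a triazolium-derived carbene would add to the aldehyde of A5, and the resulting Breslow intermediate (an acyl anion equivalent at C4) would attack the tethered aryl ketone carbon in a six-membered intramolecular crossed benzoin closure to give the racemic 3-hydroxychroman-4-one A4.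
- In its favour: it is catalytic, mild and metal-free, and the reaction class is established for chromanones. Ring A carries its oxygens from the start, so no late fluorine displacement is needed.
- Against it here: the acceptor ketone sits on an electron-rich ring with an ortho benzyloxy group and is a poor electrophile. A stereocenter is made only to be destroyed. Removing water from A4 across C2–C3 is not a simple base-induced elimination (the hydroxyl is alpha to the carbonyl and C2–H is not acidic), so it needs activation that could trigger aryl migration or touch the silyl ether. Both halves of A5 need separate preparation.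
- Comparison: the same C3–C4 bond is made as in the chosen plan, so structurally the two are equal there. This plan is the better one in mildness and in avoiding alkoxide chemistry on ring C. The chosen plan is shorter by at least the dehydration and the silyl operations and needs only an aryl aldehyde, not an aryl ketone, on ring B.

**Alternative 3:** The cut removes three ring B bonds (C5'–C6', C1'–C2', C2'–C3'), giving the chromium carbene complex A7, 5,7-bis(benzyloxy)-3-ethynylchromone A8 and one CO ligand. In the forward sense this is a Dötz benzannulation: alkyne insertion into the Cr=C bond, CO insertion to a vinylketene, 6π electrocyclisation and tautomerisation would give phenol A6, with the substituted alkyne carbon ending up next to the new C–OH.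
- In its favour: the whole pentasubstituted ring B is built in one step, and the free C2' phenol is placed para to the C5' methoxy group by the mechanism itself. The plan is highly convergent and needs no directed metalation or formylation.
- Against it here: it uses stoichiometric chromium carbonyl chemistry (toxicity, waste). A7 carries an α-methoxyalkenyl group and would be an unusually electron-rich, possibly labile carbene complex. A8 is a base-sensitive, electron-poor alkyne conjugated to the chromone and could divert to furan, cyclobutenone or indene products. A6 is a para-alkoxyphenol that may oxidise during removal of chromium. Both partners need several steps.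
- Comparison: on convergence and on the ring B substitution problem this plan is the better one. On oxidation level of the product it is the equal of the chosen plan. On safety, atom economy and predictability the chosen plan, which builds ring B by stepwise aromatic substitution from a cheap phenol, is stronger.

Key step: step 9

Remark on the chemistry: compounds 2 and 4–8 are racemic at the acetal carbon of the tetrahydropyranyl group, which is removed in step 4, and 17 is drawn as its E isomer although either enamine geometry would converge in step 9.

## Route

Step 1
Reactants: 1 3,4-dimethoxyphenol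
Product: 2 2-(3,4-dimethoxyphenoxy)tetrahydro-2H-pyran (racemic)
Conditions: 3,4-dihydro-2H-pyran, PPTS (cat.), CH2Cl2, rt
Reagents that add atoms: 3,4-dihydro-2H-pyran, C1=COCCC1
Why: Acid-catalysed addition of the phenol to the enol ether (tetrahydropyranylation) should give the mixed acetal, which is stable to organolithiums, chelates lithium for the next step and is made without a chloromethyl ether; the new acetal carbon is racemic and is lost in step 4.

Step 2
Reactants: 2 2-(3,4-dimethoxyphenoxy)tetrahydro-2H-pyran; 3 prenyl bromide (1-bromo-3-methylbut-2-ene)
Product: 6 2-[3,4-dimethoxy-2-(3-methylbut-2-en-1-yl)phenoxy]tetrahydro-2H-pyran (racemic), via aryllithium 4 (not isolated), via arylcopper 5 (not isolated)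
Conditions: n-BuLi, THF, 0 °C → rt; CuBr·SMe2, −40 °C; then 3, −40 → 0 °C
Reagents that add atoms: none
Why: Directed ortho-metalation: the C–H flanked by the acetal oxygen and the adjacent methoxy group is activated by both and should be lithiated selectively to 4. Transmetalation to arylcopper 5 should then give SN2 allylation at the unsubstituted terminus of prenyl bromide and suppress the SN2' mode.

Step 3
Reactants: 6 2-[3,4-dimethoxy-2-(3-methylbut-2-en-1-yl)phenoxy]tetrahydro-2H-pyran
Product: 8 4-[2,3-dimethoxy-6-(tetrahydro-2H-pyran-2-yloxy)phenyl]-2-methylbutan-2-ol (racemic), via tertiary hydroperoxide 7 (not isolated)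
Conditions: Co(acac)2 (cat.), PhSiH3, O2 (1 atm), i-PrOH/THF, rt
Reagents that add atoms: dioxygen, O=O
Why: Mukaiyama hydration: hydrogen-atom transfer from a cobalt hydride to the trisubstituted alkene gives the tertiary radical, which is trapped by O2, and the peroxide 7 is reduced in the flask by excess silane, so the hydroxyl lands on the tertiary carbon. The medium is neutral and mercury-free, and the masked phenol can neither be oxidised nor close to a chroman.

Step 4
Reactants: 8 4-[2,3-dimethoxy-6-(tetrahydro-2H-pyran-2-yloxy)phenyl]-2-methylbutan-2-ol
Product: 9 2-(3-hydroxy-3-methylbutyl)-3,4-dimethoxyphenol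
Conditions: PPTS (cat.), MeOH, 45 °C, under N2
Reagents that add atoms: none
Why: Acetal exchange with methanol under pyridinium catalysis should free the phenol; this acidity is far too low to ionise the tertiary alcohol, so closure to the 2,2-dimethylchroman is not expected.

Step 5
Reactants: 9 2-(3-hydroxy-3-methylbutyl)-3,4-dimethoxyphenol
Product: 11 2-hydroxy-3-(3-hydroxy-3-methylbutyl)-4,5-dimethoxybenzaldehyde, via salicyl alcohol 10 (not isolated)
Conditions: MgCl2, Et3N, (CH2O)n, MeCN, reflux; cold aq. citric acid work-up
Reagents that add atoms: formaldehyde (as paraformaldehyde), C=O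
Why: Magnesium-mediated ortho-formylation of a phenol (Casnati–Skattebøl): the magnesium phenoxide delivers formaldehyde to the only free ortho carbon, and the benzylic alkoxide 10 is oxidised by a second formaldehyde through hydride transfer. The regiochemistry is fixed by the phenol and the tertiary alcohol is a spectator.

Step 6
Reactants: 11 2-hydroxy-3-(3-hydroxy-3-methylbutyl)-4,5-dimethoxybenzaldehyde
Product: 12 2-(benzyloxy)-3-(3-hydroxy-3-methylbutyl)-4,5-dimethoxybenzaldehyde
Conditions: BnBr, K2CO3, DMF, rt
Reagents that add atoms: benzyl bromide, BrCc1ccccc1
Why: Williamson etherification of the phenoxide; carbonate does not deprotonate the tertiary alcohol, so only the phenol should be benzylated.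

Step 7
Reactants: 13 diphenylphosphine oxide; 14 morpholine
Product: 15 4-[(diphenylphosphoryl)methyl]morpholine
Conditions: (CH2O)n, toluene, 90 °C, 4 Å MS
Reagents that add atoms: formaldehyde (as paraformaldehyde), C=O
Why: Kabachnik–Fields (phospha-Mannich) condensation: the iminium ion from morpholine and formaldehyde should be captured by the P–H compound to give the α-aminomethyl phosphine oxide.

Step 8
Reactants: 12 2-(benzyloxy)-3-(3-hydroxy-3-methylbutyl)-4,5-dimethoxybenzaldehyde; 15 4-[(diphenylphosphoryl)methyl]morpholine
Product: 17 (E)-4-{2-[2-(benzyloxy)-3-(3-hydroxy-3-methylbutyl)-4,5-dimethoxyphenyl]ethenyl}morpholine, via hydroxy phosphine oxide adduct 16 (not isolated)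
Conditions: 15 (2.2 equiv), n-BuLi, THF, −78 °C; then 12, −78 → 0 °C; then t-BuOK, 0 °C → rt; cold aq. NaHCO3 work-up, crude used directly
Reagents that add atoms: none
Why: Horner–Wittig enamine synthesis: the lithiated α-amino phosphine oxide adds to the aldehyde (the first equivalent is spent on the tertiary hydroxyl), and the potassium alkoxide of adduct 16 should eliminate diphenylphosphinate by syn elimination. The conjugated E enamine is expected as the main isomer, and the geometry is immaterial for step 9.

Step 9
Reactants: 17 (E)-4-{2-[2-(benzyloxy)-3-(3-hydroxy-3-methylbutyl)-4,5-dimethoxyphenyl]ethenyl}morpholine; 18 2,4,6-trifluorobenzoyl chloride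
Product: 21 2'-(benzyloxy)-5,7-difluoro-3'-(3-hydroxy-3-methylbutyl)-4',5'-dimethoxyisoflavone, via enaminone 19 (not isolated), via hydroxymethylene ketone 20 (not isolated)
Conditions: (a) i-Pr2NEt, CH2Cl2, 0 °C → rt; (b) 0.5 M aq. HCl, THF, rt, then phase separation; (c) K2CO3, MeCN, 60 °C
Reagents that add atoms: water, O
Why: The enamine β-carbon, which carries ring B, attacks acid chloride 18 in a Stork-type C-acylation, and loss of the proton between aryl and carbonyl from the iminium ion gives the push–pull enaminone 19, forming C3–C4. Dilute acid then hydrolyses this vinylogous amide to the hydroxymethylene ketone 20, placing an oxygen from water on C2 and carrying morpholine into the aqueous layer as its salt, so that the amine cannot attack the activated fluorines. With K2CO3 the enolate oxygen adds to C8a, the fluorinated carbon ortho to the ketone, and fluoride leaves from the Meisenheimer intermediate, forming O1–C8a. The closest known reaction type is the chromone and quinolone synthesis in which an enamine or enolate is C-acylated by a 2-halobenzoyl chloride and the ring is closed by displacement of the ortho halide. Ring C closes by a six-membered addition–elimination at a trigonal carbon, best classed as 6-endo-trig because the accepting C8a=C4a bond, conjugated with C4=O, lies inside the new ring (an intramolecular oxa-Michael addition followed by loss of fluoride). No stereocenter is formed. The step needs acylation at carbon in preference to the free tertiary hydroxyl, which the far higher nucleophilicity of the enamine carbon and the absence of an acyl-transfer catalyst should secure. It also needs closure through oxygen, which is secured because nitrogen is removed before cyclisation, and the two ortho fluorines of 18 are equivalent, so only one isoflavone can form.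

Step 10
Reactants: 21 2'-(benzyloxy)-5,7-difluoro-3'-(3-hydroxy-3-methylbutyl)-4',5'-dimethoxyisoflavone
Product: 23 2',5,7-tris(benzyloxy)-3'-(3-hydroxy-3-methylbutyl)-4',5'-dimethoxyisoflavone, via monofluoro isoflavone 22 (not isolated)
Conditions: BnOH (excess), NaH, THF, 0 °C → rt; then 21, rt → 60 °C; aq. NH4Cl work-up
Reagents that add atoms: benzyl alcohol, OCc1ccccc1
Why: Nucleophilic aromatic substitution: C5–F is ortho and C7–F para to the C4 carbonyl, and sodium chelation by that carbonyl is expected to bring the first benzyloxide to C5 (22); the order of the two displacements does not affect the outcome. The first benzyloxy group sits meta to the remaining fluorine and so does not deactivate it by resonance, excess benzyl alcohol keeps the tertiary alcohol protonated, and the dry medium (NaH in THF, not in an amide solvent) keeps any alkoxide addition at C2 reversible.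

Step 11
Reactants: 23 2',5,7-tris(benzyloxy)-3'-(3-hydroxy-3-methylbutyl)-4',5'-dimethoxyisoflavone
Product: 24 2',5,7-trihydroxy-3'-(3-hydroxy-3-methylbutyl)-4',5'-dimethoxyisoflavone (target)
Conditions: H2 (1 atm), 10% Pd/C, EtOAc/MeOH, rt
Reagents that add atoms: none
Why: Hydrogenolysis of the three aryl benzyl ethers on Pd/C is neutral, so the tertiary alcohol next to the freed C2' phenol never meets acid; the reaction should be stopped at complete debenzylation so that the hindered C2=C3 bond is not reduced.

## Compound list

1 | 3,4-dimethoxyphenol | COc1ccc(O)cc1OC | starting material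
2 | 2-(3,4-dimethoxyphenoxy)tetrahydro-2H-pyran (racemic) | COc1ccc(OC2CCCCO2)cc1OC | intermediate
3 | prenyl bromide (1-bromo-3-methylbut-2-ene) | CC(C)=CCBr | starting material
4 | [2,3-dimethoxy-6-(tetrahydro-2H-pyran-2-yloxy)phenyl]lithium (racemic) | COc1ccc(OC2CCCCO2)c([Li])c1OC | intermediate (not isolated)
5 | [2,3-dimethoxy-6-(tetrahydro-2H-pyran-2-yloxy)phenyl]copper (racemic) | COc1ccc(OC2CCCCO2)c([Cu])c1OC | intermediate (not isolated)
6 | 2-[3,4-dimethoxy-2-(3-methylbut-2-en-1-yl)phenoxy]tetrahydro-2H-pyran (racemic) | COc1ccc(OC2CCCCO2)c(CC=C(C)C)c1OC | intermediate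
7 | 2-[2-(3-hydroperoxy-3-methylbutyl)-3,4-dimethoxyphenoxy]tetrahydro-2H-pyran (racemic) | COc1ccc(OC2CCCCO2)c(CCC(C)(C)OO)c1OC | intermediate (not isolated)
8 | 4-[2,3-dimethoxy-6-(tetrahydro-2H-pyran-2-yloxy)phenyl]-2-methylbutan-2-ol (racemic) | COc1ccc(OC2CCCCO2)c(CCC(C)(C)O)c1OC | intermediate
9 | 2-(3-hydroxy-3-methylbutyl)-3,4-dimethoxyphenol | COc1ccc(O)c(CCC(C)(C)O)c1OC | intermediate
10 | 6-(hydroxymethyl)-2-(3-hydroxy-3-methylbutyl)-3,4-dimethoxyphenol (as its magnesium salt in the flask) | COc1cc(CO)c(O)c(CCC(C)(C)O)c1OC | intermediate (not isolated)
11 | 2-hydroxy-3-(3-hydroxy-3-methylbutyl)-4,5-dimethoxybenzaldehyde | COc1cc(C=O)c(O)c(CCC(C)(C)O)c1OC | intermediate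
12 | 2-(benzyloxy)-3-(3-hydroxy-3-methylbutyl)-4,5-dimethoxybenzaldehyde | COc1cc(C=O)c(OCc2ccccc2)c(CCC(C)(C)O)c1OC | intermediate
13 | diphenylphosphine oxide | O=[PH](c1ccccc1)c1ccccc1 | starting material
14 | morpholine | C1COCCN1 | starting material
15 | 4-[(diphenylphosphoryl)methyl]morpholine | O=P(CN1CCOCC1)(c1ccccc1)c1ccccc1 | intermediate
16 | 1-[2-(benzyloxy)-3-(3-hydroxy-3-methylbutyl)-4,5-dimethoxyphenyl]-2-(diphenylphosphoryl)-2-(morpholin-4-yl)ethanol (racemic mixture of diastereomers, as its alkoxide in the flask) | COc1cc(C(O)C(N2CCOCC2)P(=O)(c2ccccc2)c2ccccc2)c(OCc2ccccc2)c(CCC(C)(C)O)c1OC | intermediate (not isolated)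
17 | (E)-4-{2-[2-(benzyloxy)-3-(3-hydroxy-3-methylbutyl)-4,5-dimethoxyphenyl]ethenyl}morpholine | COc1cc(/C=C/N2CCOCC2)c(OCc2ccccc2)c(CCC(C)(C)O)c1OC | intermediate
18 | 2,4,6-trifluorobenzoyl chloride | O=C(Cl)c1c(F)cc(F)cc1F | starting material
19 | 2-[2-(benzyloxy)-3-(3-hydroxy-3-methylbutyl)-4,5-dimethoxyphenyl]-3-(morpholin-4-yl)-1-(2,4,6-trifluorophenyl)prop-2-en-1-one (alkene geometry not defined) | COc1cc(C(=CN2CCOCC2)C(=O)c2c(F)cc(F)cc2F)c(OCc2ccccc2)c(CCC(C)(C)O)c1OC | intermediate (not isolated)
20 | 2-[2-(benzyloxy)-3-(3-hydroxy-3-methylbutyl)-4,5-dimethoxyphenyl]-3-hydroxy-1-(2,4,6-trifluorophenyl)prop-2-en-1-one (enol form of the β-keto aldehyde) | COc1cc(C(=CO)C(=O)c2c(F)cc(F)cc2F)c(OCc2ccccc2)c(CCC(C)(C)O)c1OC | intermediate (not isolated)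
21 | 2'-(benzyloxy)-5,7-difluoro-3'-(3-hydroxy-3-methylbutyl)-4',5'-dimethoxyisoflavone | COc1cc(-c2coc3cc(F)cc(F)c3c2=O)c(OCc2ccccc2)c(CCC(C)(C)O)c1OC | intermediate
22 | 2',5-bis(benzyloxy)-7-fluoro-3'-(3-hydroxy-3-methylbutyl)-4',5'-dimethoxyisoflavone | COc1cc(-c2coc3cc(F)cc(OCc4ccccc4)c3c2=O)c(OCc2ccccc2)c(CCC(C)(C)O)c1OC | intermediate (not isolated)
23 | 2',5,7-tris(benzyloxy)-3'-(3-hydroxy-3-methylbutyl)-4',5'-dimethoxyisoflavone | COc1cc(-c2coc3cc(OCc4ccccc4)cc(OCc4ccccc4)c3c2=O)c(OCc2ccccc2)c(CCC(C)(C)O)c1OC | intermediate
24 | 2',5,7-trihydroxy-3'-(3-hydroxy-3-methylbutyl)-4',5'-dimethoxyisoflavone | COc1cc(-c2coc3cc(O)cc(O)c3c2=O)c(O)c(CCC(C)(C)O)c1OC | target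

## Step count and least certain steps

Total step count: 11. Longest linear sequence: 10 steps (steps 1–6 and 8–11, from 1 to 24); step 7 is a one-step side branch that supplies 15.

**Step 9 (key step).** The crowded enamine carbon, flanked by an ortho-benzyloxy aryl group, may be acylated only slowly, so that acylation at the tertiary hydroxyl or unproductive acylation at nitrogen competes. During ring closure the formyl carbon of 20 may be lost by retro-Claisen cleavage before the oxygen reaches C8a. The fallback sets out from 12 and rejoins the route at 21; it replaces the enamine acylation by an oxidative aryl migration.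
- 12 is condensed with 2',4',6'-trifluoroacetophenone under Claisen–Schmidt conditions (LiOH·H2O in THF, an alcohol-free medium so that no alkoxide can displace fluorine) to give the chalcone (E)-3-[2-(benzyloxy)-3-(3-hydroxy-3-methylbutyl)-4,5-dimethoxyphenyl]-1-(2,4,6-trifluorophenyl)prop-2-en-1-one F1.
- PhI(OAc)2 in MeOH/HC(OMe)3 with catalytic acid should then induce the 1,2-shift of the electron-rich ring B from the β- to the α-carbon and give the acetal 2-[2-(benzyloxy)-3-(3-hydroxy-3-methylbutyl)-4,5-dimethoxyphenyl]-3,3-dimethoxy-1-(2,4,6-trifluorophenyl)propan-1-one F2.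
- Dilute aqueous acid unmasks 20, and K2CO3 in MeCN closes ring C exactly as in stage (c) of step 9 to give 21.

**Step 8.** The lithium alkoxide of 16 may fail to eliminate cleanly, the adduct may revert to 12, or the enamine may hydrolyse during work-up. The fallback sets out from 12 and rejoins at 17; it goes through the free aldehyde instead of the phosphorus-based olefination.
- Wittig reaction of 12 with (methoxymethyl)triphenylphosphonium chloride and t-BuOK in THF gives the enol ether 2-(benzyloxy)-3-(3-hydroxy-3-methylbutyl)-4,5-dimethoxy-1-(2-methoxyethenyl)benzene F3 as an E/Z mixture.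
- Dilute aqueous HCl in THF hydrolyses this to [2-(benzyloxy)-3-(3-hydroxy-3-methylbutyl)-4,5-dimethoxyphenyl]acetaldehyde F4.
- F4 is condensed at once with morpholine in toluene over 4 Å molecular sieves to give 17.

**Step 10.** The second displacement may stall, and under the forcing conditions then needed, alkoxide or adventitious hydroxide may add at C2 and cleave ring C with loss of the C2 carbon. The fallback sets out from 21 and rejoins at 23; it accepts that cleavage and rebuilds ring C by the classical deoxybenzoin route.
- After exhaustive benzyloxide treatment, aqueous NaOH is added so that all material converges on the deoxybenzoin 1-[2,4-bis(benzyloxy)-6-hydroxyphenyl]-2-[2-(benzyloxy)-3-(3-hydroxy-3-methylbutyl)-4,5-dimethoxyphenyl]ethan-1-one F5.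
- Heating F5 with N,N-dimethylformamide dimethyl acetal in toluene reinstalls C2 and closes ring C with loss of methanol and dimethylamine, giving 23.

**Step 3.** The radical hydration may over-reduce the alkene to the alkane, leave peroxide unreduced, or oxidise the benzylic position. The fallback sets out from 6 and rejoins at 8; it uses two-electron chemistry throughout.
- Epoxidation with mCPBA buffered by NaHCO3 in CH2Cl2 at 0 °C gives 2-{2-[(3,3-dimethyloxiran-2-yl)methyl]-3,4-dimethoxyphenoxy}tetrahydro-2H-pyran F6.
- LiAlH4 in THF delivers hydride to the less substituted epoxide carbon, leaving the hydroxyl on the tertiary carbon, which is 8.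

## Further compounds

F1 | step 9 | (E)-3-[2-(benzyloxy)-3-(3-hydroxy-3-methylbutyl)-4,5-dimethoxyphenyl]-1-(2,4,6-trifluorophenyl)prop-2-en-1-one | COc1cc(/C=C/C(=O)c2c(F)cc(F)cc2F)c(OCc2ccccc2)c(CCC(C)(C)O)c1OC
F2 | step 9 | 2-[2-(benzyloxy)-3-(3-hydroxy-3-methylbutyl)-4,5-dimethoxyphenyl]-3,3-dimethoxy-1-(2,4,6-trifluorophenyl)propan-1-one (racemic) | COc1cc(C(C(OC)OC)C(=O)c2c(F)cc(F)cc2F)c(OCc2ccccc2)c(CCC(C)(C)O)c1OC
F3 | step 8 | 2-(benzyloxy)-3-(3-hydroxy-3-methylbutyl)-4,5-dimethoxy-1-(2-methoxyethenyl)benzene (E/Z mixture) | COc1cc(C=COC)c(OCc2ccccc2)c(CCC(C)(C)O)c1OC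
F4 | step 8 | [2-(benzyloxy)-3-(3-hydroxy-3-methylbutyl)-4,5-dimethoxyphenyl]acetaldehyde | COc1cc(CC=O)c(OCc2ccccc2)c(CCC(C)(C)O)c1OC
F5 | step 10 | 1-[2,4-bis(benzyloxy)-6-hydroxyphenyl]-2-[2-(benzyloxy)-3-(3-hydroxy-3-methylbutyl)-4,5-dimethoxyphenyl]ethan-1-one | COc1cc(CC(=O)c2c(O)cc(OCc3ccccc3)cc2OCc2ccccc2)c(OCc2ccccc2)c(CCC(C)(C)O)c1OC
F6 | step 3 | 2-{2-[(3,3-dimethyloxiran-2-yl)methyl]-3,4-dimethoxyphenoxy}tetrahydro-2H-pyran (racemic mixture of diastereomers) | COc1ccc(OC2CCCCO2)c(CC2OC2(C)C)c1OC
A1 | alternative 1 | racemic 5,7-dihydroxy-3-(5,6-dimethoxy-2-oxochroman-8-yl)chroman-4-one | O=C1c2c(O)cc(O)cc2OCC1c1cc(OC)c(OC)c2CCC(=O)Oc12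
A2 | alternative 1 | phloroglucinol | Oc1cc(O)cc(O)c1
A3 | alternative 1 | 2-(5,6-dimethoxy-2-oxochroman-8-yl)acrylic acid | C=C(C(=O)O)c1cc(OC)c(OC)c2CCC(=O)Oc12
A4 | alternative 2 | racemic 5,7-bis(benzyloxy)-3-[2-(benzyloxy)-4,5-dimethoxy-3-(3-methyl-3-triethylsilyloxybutyl)phenyl]-3-hydroxychroman-4-one | O=C1c2c(OCc3ccccc3)cc(OCc3ccccc3)cc2OCC1(O)c1cc(OC)c(OC)c(CCC(C)(C)O[Si](CC)(CC)CC)c1OCc1ccccc1
A5 | alternative 2 | 2,4-bis(benzyloxy)-6-{2-[2-(benzyloxy)-4,5-dimethoxy-3-(3-methyl-3-triethylsilyloxybutyl)phenyl]-2-oxoethoxy}benzaldehyde | O=Cc1c(OCc2ccccc2)cc(OCc2ccccc2)cc1OCC(=O)c1cc(OC)c(OC)c(CCC(C)(C)O[Si](CC)(CC)CC)c1OCc1ccccc1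
A6 | alternative 3 | 5,7-bis(benzyloxy)-2'-hydroxy-4',5'-dimethoxy-3'-(3-methyl-3-triethylsilyloxybutyl)isoflavone | COc1cc(-c2coc3cc(OCc4ccccc4)cc(OCc4ccccc4)c3c2=O)c(O)c(CCC(C)(C)O[Si](CC)(CC)CC)c1OC
A7 | alternative 3 | pentacarbonyl[(2Z)-1,2-dimethoxy-6-methyl-6-(triethylsilyloxy)hept-2-en-1-ylidene]chromium | COC(=[Cr](=C=O)(=C=O)(=C=O)(=C=O)=C=O)/C(OC)=C/CCC(C)(C)O[Si](CC)(CC)CC
A8 | alternative 3 | 5,7-bis(benzyloxy)-3-ethynyl-4H-chromen-4-one | C#Cc1coc2cc(OCc3ccccc3)cc(OCc3ccccc3)c2c1=O
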